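## Analysis of the target

Gericudranin D (18) is a (2R,3R)-dihydroflavonol. Ring C of the chroman-4-one carries the C4 ketone, a hydroxyl at C3 and a 4-hydroxyphenyl group (ring B) at C2. Ring A is fully substituted, with hydroxyls at C5 and C7 and 4-hydroxybenzyl groups at C6 and C8. The two stereocentres, C2 and C3, are adjacent and trans, with aryl and hydroxyl both equatorial; this is also the thermodynamically preferred arrangement, because C3 is epimerisable next to the ketone. The sensitive points all lie in ring C: base generates the C3 enolate, which expels O1 from C2 and opens the ring; acid can ionise the C2–O1 bond, since C2 is benzylic and para-oxygenated; and the α-ketol is easily dehydrogenated to the flavonol. The main difficulty is ring A: a phloroglucinol nucleus with no free position, in which two carbon substituents alternate with three oxygens, is hard to reach by C-benzylation of a preformed arene, and it must be combined with two stereocentres that tolerate neither strong base nor strong acid. The strategy rests on one structural feature: C5–C6–C7–C8 of ring A, with oxygen at C5 and C7 and benzyl at C6 and C8, is the carbon chain of the self-Claisen product of a 3-arylpropanoate. The remaining edge, C4a–C8a, is the enone double bond of a 2-aryl-3-oxy-2,3-dihydropyran-4-one that already holds O1, C2, C3 and C4, so ring A is built last, onto a complete and enantioenriched ring C.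

## Retrosynthetic reasoning

**Protecting groups.** Gericudranin D (18) is traced back to its tribenzyl ether 17 and this to the 3-O-silyl ether 16; only O–benzyl and O–Si bonds are cut. Benzyl ethers are preferred to acetal-type phenol protection because the key step combines a strong silyl Lewis acid with a ketene acetal, conditions under which an aryl acetal would ionise and alkylate the diene. Aryl benzyl ethers are inert there and towards the strong bases of the fragment syntheses, and they leave at the end by neutral hydrogenolysis, which spares ring C. The silyl ether at C3 is removed first so that the last intermediate, 17, is still easy to purify.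

**Ring A.** In 16 the bonds C4a–C5 and C8–C8a are cut, which leads to bromo dihydropyranone 8 and bis(silyloxy)diene 13. These bonds separate a four-carbon unit that carries every substituent of ring A in the right order from an enone edge belonging to a ring C in which C2 and C3 are already fixed. No C–O or benzyl–arene bond has to be made on the crowded arene, and no stereocentre has to be created. The forward reaction must join the nucleophilic terminus of 13 to the β-carbon of the vinylogous ester of 8 (C8 to C8a) and close the ring between the ketene acetal carbon and the bromine-bearing α-carbon (C5 to C4a). It must then aromatise by loss of the bromine together with H8a and of the methoxy group together with H8; the bromine thus stands for the oxidation level of the arene.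

**Pyranone.** 8 is simplified by removing the bromine (to 7), the silyl group (to 6) and the C3 oxygen (to 4). Bromination comes last because C5 of a vinylogous ester is cleanly attacked by an electrophile, whereas a bromo enone would not survive the enolisation needed to oxidise C3. The C3 oxygen is introduced through silyl dienol ether 5, anti to the aryl group at C2, so that C2 controls C3.

**Hetero-Diels–Alder.** In 4 the bonds C2–C3 and O1–C6 are cut, giving aldehyde 1 and diene 2. This is the shortest entry to an enantioenriched 2-aryl dihydropyranone. The forward reaction sets, under catalyst control, the one stereocentre from which the other follows.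

**Diene.** 13 is the doubly O-silylated form of β-keto ester 11, reached through the mono-silyl enol ether 12. In 11 the C2–C3 bond (C6–C7 of the target) is cut, giving two molecules of ester 10, made by benzylation of phenol 9. One ester thus supplies both benzyl groups, the oxygens at C5 and C7 and four ring carbons without any selectivity problem.

## Alternatives that were turned down

**Alternative 1:** The disconnection is C4–C4a. The forward key step activates the carboxyl group of (2R,3R)-2-acetoxy-3-(4-acetoxyphenyl)-3-{3,5-bis(benzyloxy)-2,4-bis[4-(benzyloxy)benzyl]phenoxy}propanoic acid A2 as a mixed anhydride and acylates the single free position of ring A. This intramolecular Friedel–Crafts reaction closes ring C and gives 3,4'-di-O-acetyl-5,7,4'',4'''-tetra-O-benzyl gericudranin D A1.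
- For: the acylation of electron-rich aryl ethers is well precedented, the regiochemistry is automatic, and C2 and C3 are in place before the ring closes. On precedent for the key step this alternative is stronger than the chosen route.
- Against: A2 can only be reached after two controlled C-benzylations of a phloroglucinol nucleus, differentiation of its three oxygens, and an aryl ether formation at a benzylic carbon with a doubly ortho-substituted phenol under clean inversion. The strongly acidic acylation medium then threatens that same C2–O bond, the benzyl ether peri to the new ketone, and β-elimination of the aryloxy group from the activated acid. Two kinds of protecting group must be removed afterwards, the acetates under conditions that ring C tolerates poorly.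
- Comparison: the chosen route is shorter, avoids any alkylation of a phloroglucinol, and exposes the stereocentres to no strong protic acid.

**Alternative 2:** The disconnections are C4a–C4, C4–C3 and O1–C2. In the forward step a divalent palladium–phosphine precatalyst with a secondary amine joins 2-iodo-3,5-bis(methoxymethoxy)-4,6-bis[4-(methoxymethoxy)benzyl]phenol A4, a carbonyl unit and 1-ethynyl-4-(methoxymethoxy)benzene A5 in a carbonylative Sonogashira coupling. In-situ 6-endo closure gives 5,7-bis(methoxymethoxy)-6,8-bis[4-(methoxymethoxy)benzyl]-2-[4-(methoxymethoxy)phenyl]-4H-chromen-4-one A3.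
- For: it is convergent, catalytic, forms three bonds in one operation, and is well precedented for flavones; here it is clearly stronger than the chosen key step.
- Against: A3 is flat, so both stereocentres must be introduced afterwards by enantioselective reduction of C2=C3 and hydroxylation at C3 on a hindered 5-oxygenated flavone, which is the actual problem of the target postponed. A4 again needs the fully substituted ring A, now with an iodine between two ortho substituents, where oxidative addition is slow. 5-Exo closure to the aurone competes.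
- Comparison: the chosen route settles C2 and C3 first by catalyst and substrate control and needs only deprotection after its key step.

**Alternative 3:** The disconnection is C3–C4. A chiral triazolium-derived carbene converts the ring A aldehyde of racemic 2-{2-formyl-3,5-bis(methoxymethoxy)-4,6-bis[4-(methoxymethoxy)benzyl]phenoxy}-2-[4-(methoxymethoxy)phenyl]acetaldehyde A7 into an acyl anion equivalent. This adds to the side-chain aldehyde while the labile α-centre racemises, giving (2R,3R)-3-hydroxy-5,7-bis(methoxymethoxy)-6,8-bis[4-(methoxymethoxy)benzyl]-2-[4-(methoxymethoxy)phenyl]chroman-4-one A6.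
- For: ring C and both stereocentres arise in one catalytic step at the right oxidation level, and only one deprotection follows. In steps after the key step it is shorter than the chosen route.
- Against: the doubly ortho-substituted, electron-rich aryl aldehyde is the poorer partner for the carbene, so the aliphatic aldehyde is likely to become the acyl anion and give the isomeric 4-hydroxychroman-3-one. A dynamic resolution in an aldehyde–aldehyde crossed benzoin reaction giving a trans ketol has no close precedent, the product ketol is epimerisable and the addition reversible under the basic conditions. A7 again requires the fully substituted ring A.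
- Comparison: both routes carry an unprecedented key step, but here enantio-, diastereo- and chemoselectivity all sit in the uncertain step, whereas the uncertain step of the chosen route creates no stereocentre.

Key step: step 9

Remark 1: (S)-BINOL is assumed to direct the diene to the Si face of aldehyde 1 with the titanium catalyst; if the sense is opposite for this aldehyde, (R)-BINOL is used instead.
Remark 2: compounds 1, 2 and 9 are taken as commercial.

## Route

Step 1
Reactants: 1 4-(benzyloxy)benzaldehyde; 2 (E)-1-methoxy-3-(trimethylsilyloxy)buta-1,3-diene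
Product: 4 (S)-2-[4-(benzyloxy)phenyl]-2,3-dihydro-4H-pyran-4-one, via aldol adduct 3 (not isolated)
Conditions: Ti(OiPr)4 (10 mol %), (S)-BINOL (20 mol %), 4 Å MS, Et2O, −20 °C; then CF3CO2H, CH2Cl2, 0 °C
Reagents that add atoms: none
Why: Enantioselective hetero-Diels–Alder reaction in its stepwise form (Mukaiyama aldol addition, then acid-induced oxa-Michael closure with loss of methanol); the chiral titanium BINOLate shields one face of the bound aldehyde so that the diene terminus should add to the Si face, which sets C2 as (S) in 4 (the same spatial arrangement is called (R) once C3 bears oxygen).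

Step 2
Reactants: 4 (S)-2-[4-(benzyloxy)phenyl]-2,3-dihydro-4H-pyran-4-one
Product: 6 (2R,3R)-2-[4-(benzyloxy)phenyl]-3-hydroxy-2,3-dihydro-4H-pyran-4-one, via silyl dienol ether 5 (not isolated)
Conditions: TMSOTf, Et3N, CH2Cl2, 0 °C (crude 5 taken up in pentane, filtered, concentrated); DMDO, acetone/CH2Cl2, −78 → 0 °C; then 1 M HCl, THF, 0 °C
Reagents that add atoms: dimethyldioxirane, CC1(C)OO1
Why: Rubottom oxidation; C3 is the most nucleophilic carbon of the cross-conjugated dienol ether 5 because attack there leaves a cation stabilised by both oxygens, and the dioxirane should approach C3 anti to the C2 aryl group, which sets C3 as (R), trans to the aryl group. Trans is also the thermodynamic isomer, so any cis material can be equilibrated through the enol.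

Step 3
Reactants: 6 (2R,3R)-2-[4-(benzyloxy)phenyl]-3-hydroxy-2,3-dihydro-4H-pyran-4-one
Product: 7 (2R,3R)-2-[4-(benzyloxy)phenyl]-3-(tert-butyldimethylsilyloxy)-2,3-dihydro-4H-pyran-4-one
Conditions: TBSCl, imidazole, DMF, rt
Reagents that add atoms: tert-butyldimethylsilyl chloride, CC(C)(C)[Si](C)(C)Cl
Why: Standard silylation of a secondary α-hydroxy ketone; the mild base does not enolise C3, and the bulky silyl ether keeps the C3 oxygen out of the later Lewis acid step.

Step 4
Reactants: 7 (2R,3R)-2-[4-(benzyloxy)phenyl]-3-(tert-butyldimethylsilyloxy)-2,3-dihydro-4H-pyran-4-one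
Product: 8 (2R,3R)-2-[4-(benzyloxy)phenyl]-5-bromo-3-(tert-butyldimethylsilyloxy)-2,3-dihydro-4H-pyran-4-one
Conditions: NBS (1.05 equiv), CH2Cl2, 0 °C → rt, dark
Reagents that add atoms: N-bromosuccinimide, O=C1CCC(=O)N1Br
Why: Electrophilic α-halogenation of a vinylogous ester; C5 is the nucleophilic β-carbon of the O1–C6=C5 enol ether, bromonium transfer gives the oxocarbenium ion and loss of H5 restores the enone. The aryl benzyl ether is far less nucleophilic, and C2 and C3 are not touched.

Step 5
Reactants: 9 methyl 3-(4-hydroxyphenyl)propanoate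
Product: 10 methyl 3-[4-(benzyloxy)phenyl]propanoate
Conditions: BnBr, K2CO3, acetone, reflux
Reagents that add atoms: benzyl bromide, BrCc1ccccc1
Why: Williamson ether synthesis on a phenol; the methyl ester is inert to carbonate in acetone.

Step 6
Reactants: 10 methyl 3-[4-(benzyloxy)phenyl]propanoate (two equivalents)
Product: 11 methyl 2-[4-(benzyloxy)benzyl]-5-[4-(benzyloxy)phenyl]-3-oxopentanoate (racemic)
Conditions: NaH, MeOH (cat.), THF, reflux; then 1 M HCl
Reagents that add atoms: none
Why: Claisen self-condensation; the equilibrium is pulled by deprotonation of 11 at the one acidic hydrogen left between its carbonyl groups, and benzyl ethers are inert to the base.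

Step 7
Reactants: 11 methyl 2-[4-(benzyloxy)benzyl]-5-[4-(benzyloxy)phenyl]-3-oxopentanoate
Product: 12 methyl 2-[4-(benzyloxy)benzyl]-5-[4-(benzyloxy)phenyl]-3-(trimethylsilyloxy)pent-2-enoate (E/Z mixture)
Conditions: Me3SiCl, Et3N, toluene, rt
Reagents that add atoms: chlorotrimethylsilane, C[Si](C)(C)Cl
Why: O-Silylation of the enol of a β-keto ester with an amine base gives the conjugated 3-silyloxy enoate; the alkene geometry is irrelevant because both trigonal carbons end up in the arene.

Step 8
Reactants: 12 methyl 2-[4-(benzyloxy)benzyl]-5-[4-(benzyloxy)phenyl]-3-(trimethylsilyloxy)pent-2-enoate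
Product: 13 1-methoxy-1,3-bis(trimethylsilyloxy)-2,4-bis[4-(benzyloxy)benzyl]buta-1,3-diene (geometry not defined)
Conditions: LiN(iPr)2, THF, −78 °C; then Me3SiCl, −78 °C → rt; filtered under argon, used crude
Reagents that add atoms: chlorotrimethylsilane, C[Si](C)(C)Cl
Why: Kinetic γ-deprotonation of the vinylogous ester at C4 and O-silylation of the dienolate, the usual two-stage preparation of 1-alkoxy-1,3-bis(silyloxy)dienes; the diene is hydrolytically labile and is therefore not purified.

Step 9
Reactants: 8 (2R,3R)-2-[4-(benzyloxy)phenyl]-5-bromo-3-(tert-butyldimethylsilyloxy)-2,3-dihydro-4H-pyran-4-one; 13 1-methoxy-1,3-bis(trimethylsilyloxy)-2,4-bis[4-(benzyloxy)benzyl]buta-1,3-diene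
Product: 16 (2R,3R)-6,8-bis[4-(benzyloxy)benzyl]-2-[4-(benzyloxy)phenyl]-3-(tert-butyldimethylsilyloxy)-5,7-dihydroxychroman-4-one, via bromo cycloadduct 14 (not isolated), via bis(trimethylsilyl) ether 15 (not isolated)
Conditions: 8, TMSOTf (1.1 equiv), CH2Cl2, −78 °C; 13 (1.8 equiv), −78 → −20 °C; then Et3N (5 equiv), −20 °C → rt; then 1 M HCl, THF, 0 °C
Reagents that add atoms: none
Why: Proposed new method: silylation of the vinylogous-ester carbonyl of 8 by TMSOTf should give a 4-silyloxy oxocarbenium ion whose only electrophilic carbon is C6 of the pyranone (future C8a), and the terminal, most nucleophilic carbon of 13 (future C8) adds there in a Mukaiyama–Michael step. The cation left on the diene fragment is an O-silylated β-silyloxy acrylate with its charge at the future C5, and the bromo silyl enol ether just formed at C4=C4a should attack it, so that ring A closes by C4a–C5 bond formation in a 6-(enolexo)-exo-trig mode and gives 14; the two bonds together amount to a stepwise, polarised [4+2] annulation. The silyl triflate then ionises the mixed ketal at C5 with loss of MeOSiMe3, Et3N removes H8 and then H8a together with bromide, and this 1,2-elimination across C4a–C8a is driven by formation of the arene 15, whose two aryl silyl ethers are hydrolysed in the acidic work-up. The closest known reaction types are the silyl triflate-mediated conjugate addition of 1,3-bis(silyloxy)dienes to chromones and the Diels–Alder/dehydrohalogenation sequence of 1-alkoxy-1,3-bis(silyloxy)dienes with 2-haloquinones; neither has been run on a halogenated dihydropyranone. No stereocentre is created: the sp3 centres of 14 at C4a, C5, C8 and C8a are erased on aromatisation, and C2 and C3 take no part. The step needs regioselectivity (C8 to C8a rather than C5 to C8a), secured by the matched polarity of the oxocarbenium carbon and the diene terminus; it also needs aromatisation to win over expulsion of O1 from C8a, which is favoured because the bromine at C4a already carries the oxidation level of the arene and the C7 oxygen stays silylated, so that no free enolate at C8 arises before the arene has formed.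

Step 10
Reactants: 16 (2R,3R)-6,8-bis[4-(benzyloxy)benzyl]-2-[4-(benzyloxy)phenyl]-3-(tert-butyldimethylsilyloxy)-5,7-dihydroxychroman-4-one
Product: 17 (2R,3R)-6,8-bis[4-(benzyloxy)benzyl]-2-[4-(benzyloxy)phenyl]-3,5,7-trihydroxychroman-4-one
Conditions: HF·pyridine, THF/pyridine, 0 °C → rt
Reagents that add atoms: none
Why: Fluoride-induced cleavage of the secondary silyl ether under buffered, weakly acidic conditions, which avoid the C3 enolate and hence ring opening and epimerisation; aryl benzyl ethers are stable.

Step 11
Reactants: 17 (2R,3R)-6,8-bis[4-(benzyloxy)benzyl]-2-[4-(benzyloxy)phenyl]-3,5,7-trihydroxychroman-4-one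
Product: 18 gericudranin D, (2R,3R)-3,5,7-trihydroxy-6,8-bis(4-hydroxybenzyl)-2-(4-hydroxyphenyl)chroman-4-one
Conditions: H2 (1 atm), 10% Pd/C, EtOAc/MeOH, rt
Reagents that add atoms: none
Why: Hydrogenolysis of the three aryl benzyl ethers on palladium under neutral conditions; the diarylmethane C–C bonds are inert, and the C2–O1 benzylic ether and the hydrogen-bonded aryl ketone should react much more slowly, so the reaction is stopped after uptake of three equivalents of hydrogen.

## Compound list

1 | 4-(benzyloxy)benzaldehyde | O=Cc1ccc(OCc2ccccc2)cc1 | starting material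
2 | (E)-1-methoxy-3-(trimethylsilyloxy)buta-1,3-diene | CO/C=C/C(=C)O[Si](C)(C)C | starting material
3 | (S,E)-5-[4-(benzyloxy)phenyl]-1-methoxy-5-(trimethylsilyloxy)pent-1-en-3-one | CO/C=C/C(=O)C[C@H](O[Si](C)(C)C)c1ccc(OCc2ccccc2)cc1 | intermediate
4 | (S)-2-[4-(benzyloxy)phenyl]-2,3-dihydro-4H-pyran-4-one | O=C1C=CO[C@H](c2ccc(OCc3ccccc3)cc2)C1 | intermediate
5 | (S)-2-[4-(benzyloxy)phenyl]-4-(trimethylsilyloxy)-2H-pyran | C[Si](C)(C)OC1=C[C@@H](c2ccc(OCc3ccccc3)cc2)OC=C1 | intermediate
6 | (2R,3R)-2-[4-(benzyloxy)phenyl]-3-hydroxy-2,3-dihydro-4H-pyran-4-one | O=C1C=CO[C@H](c2ccc(OCc3ccccc3)cc2)[C@H]1O | intermediate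
7 | (2R,3R)-2-[4-(benzyloxy)phenyl]-3-(tert-butyldimethylsilyloxy)-2,3-dihydro-4H-pyran-4-one | O=C1C=CO[C@H](c2ccc(OCc3ccccc3)cc2)[C@H]1O[Si](C)(C)C(C)(C)C | intermediate
8 | (2R,3R)-2-[4-(benzyloxy)phenyl]-5-bromo-3-(tert-butyldimethylsilyloxy)-2,3-dihydro-4H-pyran-4-one | O=C1C(Br)=CO[C@H](c2ccc(OCc3ccccc3)cc2)[C@H]1O[Si](C)(C)C(C)(C)C | intermediate
9 | methyl 3-(4-hydroxyphenyl)propanoate | COC(=O)CCc1ccc(O)cc1 | starting material
10 | methyl 3-[4-(benzyloxy)phenyl]propanoate | COC(=O)CCc1ccc(OCc2ccccc2)cc1 | intermediate
11 | methyl 2-[4-(benzyloxy)benzyl]-5-[4-(benzyloxy)phenyl]-3-oxopentanoate (racemic) | COC(=O)C(Cc1ccc(OCc2ccccc2)cc1)C(=O)CCc1ccc(OCc2ccccc2)cc1 | intermediate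
12 | methyl 2-[4-(benzyloxy)benzyl]-5-[4-(benzyloxy)phenyl]-3-(trimethylsilyloxy)pent-2-enoate (E/Z mixture) | COC(=O)C(Cc1ccc(OCc2ccccc2)cc1)=C(CCc1ccc(OCc2ccccc2)cc1)O[Si](C)(C)C | intermediate
13 | 1-methoxy-1,3-bis(trimethylsilyloxy)-2,4-bis[4-(benzyloxy)benzyl]buta-1,3-diene (geometry not defined) | COC(O[Si](C)(C)C)=C(Cc1ccc(OCc2ccccc2)cc1)C(O[Si](C)(C)C)=CCc1ccc(OCc2ccccc2)cc1 | intermediate
14 | (2R,3R)-6,8-bis[4-(benzyloxy)benzyl]-2-[4-(benzyloxy)phenyl]-4a-bromo-3-(tert-butyldimethylsilyloxy)-5-methoxy-5,7-bis(trimethylsilyloxy)-2,3,4a,5,8,8a-hexahydro-4H-chromen-4-one (isomer mixture at C4a, C5, C8, C8a) | O=C1C2(Br)C(OC)(O[Si](C)(C)C)C(Cc3ccc(OCc4ccccc4)cc3)=C(O[Si](C)(C)C)C(Cc3ccc(OCc4ccccc4)cc3)C2O[C@H](c2ccc(OCc3ccccc3)cc2)[C@H]1O[Si](C)(C)C(C)(C)C | intermediate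
15 | (2R,3R)-6,8-bis[4-(benzyloxy)benzyl]-2-[4-(benzyloxy)phenyl]-3-(tert-butyldimethylsilyloxy)-5,7-bis(trimethylsilyloxy)chroman-4-one | O=C1c2c(O[Si](C)(C)C)c(Cc3ccc(OCc4ccccc4)cc3)c(O[Si](C)(C)C)c(Cc3ccc(OCc4ccccc4)cc3)c2O[C@H](c2ccc(OCc3ccccc3)cc2)[C@H]1O[Si](C)(C)C(C)(C)C | intermediate
16 | (2R,3R)-6,8-bis[4-(benzyloxy)benzyl]-2-[4-(benzyloxy)phenyl]-3-(tert-butyldimethylsilyloxy)-5,7-dihydroxychroman-4-one | O=C1c2c(O)c(Cc3ccc(OCc4ccccc4)cc3)c(O)c(Cc3ccc(OCc4ccccc4)cc3)c2O[C@H](c2ccc(OCc3ccccc3)cc2)[C@H]1O[Si](C)(C)C(C)(C)C | intermediate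
17 | (2R,3R)-6,8-bis[4-(benzyloxy)benzyl]-2-[4-(benzyloxy)phenyl]-3,5,7-trihydroxychroman-4-one | O=C1c2c(O)c(Cc3ccc(OCc4ccccc4)cc3)c(O)c(Cc3ccc(OCc4ccccc4)cc3)c2O[C@H](c2ccc(OCc3ccccc3)cc2)[C@H]1O | intermediate
18 | gericudranin D | O=C1c2c(O)c(Cc3ccc(O)cc3)c(O)c(Cc3ccc(O)cc3)c2O[C@H](c2ccc(O)cc2)[C@H]1O | target

## Step count and least certain steps

Total: 11 steps. Longest linear sequence: 7 steps (steps 1, 2, 3, 4, 9, 10, 11; the diene branch, steps 5 to 8 followed by 9 to 11, is equally long).

**Step 9 (key step).** Several processes may defeat it.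
- The second C–C bond may fail to form, because the bromo silyl enol ether is a weakened nucleophile; the sequence then stops after conjugate addition.
- The C8a–O1 bond may ionise with help from the C7 silyl enol ether, and transfer of positive bromine to a nucleophile would then leave ring C open for good.
- Acid may ionise the para-benzyloxy-stabilised benzylic C2–O1 bond and erode the configuration at C2.
- Enol silylation across C3–C4 after the amine is added may epimerise C3 on reprotonation.
- The diene may be protodesilylated before it reacts.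

Fallback by known chemistry, setting out from aldehyde 1 and returning at 17:
- Commercial 2,4,6-trihydroxyacetophenone is C-benzylated at both free ring positions with 4-(benzyloxy)benzyl chloride (KOH, aqueous MeOH) to 1-{3,5-bis[4-(benzyloxy)benzyl]-2,4,6-trihydroxyphenyl}ethanone F1.
- MOMCl/NaH in DMF converts this into 1-{3,5-bis[4-(benzyloxy)benzyl]-2,4,6-tris(methoxymethoxy)phenyl}ethanone F2.
- Claisen–Schmidt condensation with 1 (KOH, EtOH) gives (E)-3-[4-(benzyloxy)phenyl]-1-{3,5-bis[4-(benzyloxy)benzyl]-2,4,6-tris(methoxymethoxy)phenyl}prop-2-en-1-one F3.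
- Juliá–Colonna epoxidation (poly-L-leucine, urea–H2O2, DBU, THF; the antipode that delivers the αR,βS epoxide) gives {(2R,3S)-3-[4-(benzyloxy)phenyl]oxiran-2-yl}{3,5-bis[4-(benzyloxy)benzyl]-2,4,6-tris(methoxymethoxy)phenyl}methanone F4.
- HCl in MeOH at 45 °C removes the three acetals, and the freed ortho phenol opens the epoxide at the benzylic carbon with inversion, which should give the trans dihydroflavonol 17.

**Step 1.** Addition to the electron-rich aldehyde may be slow, so that an uncatalysed background reaction lowers the facial selectivity. Fallback from 1, returning at 4: aldol addition of the boron enolate of 4-(trimethylsilyl)but-3-yn-2-one (Ipc2BCl of the antipode that gives the S carbinol, iPr2NEt, Et2O, −78 °C) to 1 gives (S)-1-[4-(benzyloxy)phenyl]-1-hydroxy-5-(trimethylsilyl)pent-4-yn-3-one F5. K2CO3 in MeOH then removes the silyl group and closes the ring by 6-endo-dig oxa-Michael addition to give 4.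

**Step 2.** Oxidation may occur at the C5=C6 enol ether instead of C3=C4, the oxidant may approach syn to the aryl group, or 5 may hydrolyse back to 4 before it is oxidised. Fallback from 4, returning at 6: radical α'-acetoxylation with Mn(OAc)3·2H2O in refluxing benzene, which on dihydropyranones goes trans to the C2 substituent, gives (2R,3R)-3-acetoxy-2-[4-(benzyloxy)phenyl]-2,3-dihydro-4H-pyran-4-one F6. Mild methanolysis (K2CO3, MeOH, 0 °C) then gives 6.

**Step 8.** γ-Deprotonation may be incomplete, C-silylation may compete, and the diene may hydrolyse on handling. Fallback from 11, returning at 13 without passing through 12: NaH (THF, 0 °C) and then n-BuLi (−78 °C) generate sodium lithium 1-methoxy-2,4-bis[4-(benzyloxy)benzyl]buta-1,3-diene-1,3-diolate F7, which is silylated on both oxygens with Me3SiCl to give 13.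

**Step 10.** Cleavage of the hindered silyl ether next to the ketone may be slow, and forcing it risks opening of ring C at C2–O1 or dehydrogenation to the flavonol. Fallback from 16, returning at 18: the order is reversed. Hydrogenolysis (H2, Pd/C, EtOAc/MeOH) first gives (2R,3R)-3-(tert-butyldimethylsilyloxy)-5,7-dihydroxy-6,8-bis(4-hydroxybenzyl)-2-(4-hydroxyphenyl)chroman-4-one F8, and the silyl ether is then removed with 3 M HCl in MeOH at 40 °C to give 18.

## Further compounds

F1 | step 9 | 1-{3,5-bis[4-(benzyloxy)benzyl]-2,4,6-trihydroxyphenyl}ethanone | CC(=O)c1c(O)c(Cc2ccc(OCc3ccccc3)cc2)c(O)c(Cc2ccc(OCc3ccccc3)cc2)c1O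
F2 | step 9 | 1-{3,5-bis[4-(benzyloxy)benzyl]-2,4,6-tris(methoxymethoxy)phenyl}ethanone | CC(=O)c1c(OCOC)c(Cc2ccc(OCc3ccccc3)cc2)c(OCOC)c(Cc2ccc(OCc3ccccc3)cc2)c1OCOC
F3 | step 9 | (E)-3-[4-(benzyloxy)phenyl]-1-{3,5-bis[4-(benzyloxy)benzyl]-2,4,6-tris(methoxymethoxy)phenyl}prop-2-en-1-one | O=C(/C=C/c1ccc(OCc2ccccc2)cc1)c1c(OCOC)c(Cc2ccc(OCc3ccccc3)cc2)c(OCOC)c(Cc2ccc(OCc3ccccc3)cc2)c1OCOC
F4 | step 9 | {(2R,3S)-3-[4-(benzyloxy)phenyl]oxiran-2-yl}{3,5-bis[4-(benzyloxy)benzyl]-2,4,6-tris(methoxymethoxy)phenyl}methanone | O=C(c1c(OCOC)c(Cc2ccc(OCc3ccccc3)cc2)c(OCOC)c(Cc2ccc(OCc3ccccc3)cc2)c1OCOC)[C@@H]1O[C@H]1c1ccc(OCc2ccccc2)cc1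
F5 | step 1 | (S)-1-[4-(benzyloxy)phenyl]-1-hydroxy-5-(trimethylsilyl)pent-4-yn-3-one | C[Si](C)(C)C#CC(=O)C[C@H](O)c1ccc(OCc2ccccc2)cc1
F6 | step 2 | (2R,3R)-3-acetoxy-2-[4-(benzyloxy)phenyl]-2,3-dihydro-4H-pyran-4-one | O=C1C=CO[C@H](c2ccc(OCc3ccccc3)cc2)[C@H]1OC(C)=O
F7 | step 8 | sodium lithium 1-methoxy-2,4-bis[4-(benzyloxy)benzyl]buta-1,3-diene-1,3-diolate | COC([O-])=C(Cc1ccc(OCc2ccccc2)cc1)C([O-])=CCc1ccc(OCc2ccccc2)cc1.[Na+].[Li+]
F8 | step 10 | (2R,3R)-3-(tert-butyldimethylsilyloxy)-5,7-dihydroxy-6,8-bis(4-hydroxybenzyl)-2-(4-hydroxyphenyl)chroman-4-one | O=C1c2c(O)c(Cc3ccc(O)cc3)c(O)c(Cc3ccc(O)cc3)c2O[C@H](c2ccc(O)cc2)[C@H]1O[Si](C)(C)C(C)(C)C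
A1 | alternative 1 | 3,4'-di-O-acetyl-5,7,4'',4'''-tetra-O-benzyl gericudranin D | O=C1c2c(OCc3ccccc3)c(Cc3ccc(OCc4ccccc4)cc3)c(OCc3ccccc3)c(Cc3ccc(OCc4ccccc4)cc3)c2O[C@H](c2ccc(OC(C)=O)cc2)[C@H]1OC(C)=O
A2 | alternative 1 | (2R,3R)-2-acetoxy-3-(4-acetoxyphenyl)-3-{3,5-bis(benzyloxy)-2,4-bis[4-(benzyloxy)benzyl]phenoxy}propanoic acid | c1c(OCc2ccccc2)c(Cc2ccc(OCc3ccccc3)cc2)c(OCc2ccccc2)c(Cc2ccc(OCc3ccccc3)cc2)c1O[C@H](c1ccc(OC(C)=O)cc1)[C@H](C(=O)O)OC(C)=O
A3 | alternative 2 | 5,7-bis(methoxymethoxy)-6,8-bis[4-(methoxymethoxy)benzyl]-2-[4-(methoxymethoxy)phenyl]-4H-chromen-4-one | O=c1cc(-c2ccc(OCOC)cc2)oc2c(Cc3ccc(OCOC)cc3)c(OCOC)c(Cc3ccc(OCOC)cc3)c(OCOC)c12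
A4 | alternative 2 | 2-iodo-3,5-bis(methoxymethoxy)-4,6-bis[4-(methoxymethoxy)benzyl]phenol | Oc1c(I)c(OCOC)c(Cc2ccc(OCOC)cc2)c(OCOC)c1Cc1ccc(OCOC)cc1
A5 | alternative 2 | 1-ethynyl-4-(methoxymethoxy)benzene | C#Cc1ccc(OCOC)cc1
A6 | alternative 3 | (2R,3R)-3-hydroxy-5,7-bis(methoxymethoxy)-6,8-bis[4-(methoxymethoxy)benzyl]-2-[4-(methoxymethoxy)phenyl]chroman-4-one | O=C1c2c(OCOC)c(Cc3ccc(OCOC)cc3)c(OCOC)c(Cc3ccc(OCOC)cc3)c2O[C@H](c2ccc(OCOC)cc2)[C@H]1O
A7 | alternative 3 | 2-{2-formyl-3,5-bis(methoxymethoxy)-4,6-bis[4-(methoxymethoxy)benzyl]phenoxy}-2-[4-(methoxymethoxy)phenyl]acetaldehyde (racemic) | O=Cc1c(OCOC)c(Cc2ccc(OCOC)cc2)c(OCOC)c(Cc2ccc(OCOC)cc2)c1OC(C=O)c1ccc(OCOC)cc1
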